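**Plan**
1. Cuts: the O6 methyl, O3 benzoyl and O2 acetyl groups go on last. The cis C1–OH/C2–O pair is read as an osmylated C1=C2 alkene, so the ring is a masked cis-3,6-dioxygenated cyclohexa-1,4-diene. Both ring alkenes, C4=C5 and C1=C2, are cut as olefin metatheses, leaving a C5–C6–C1(C7) dienol and penta-1,4-dien-3-ol (C2–C3–C4).
2. Enabling feature: O3 and O6 stand cis on the two sp3 ring carbons that lie between both alkenes. One O3–Si–O6 bridge can therefore tie the two three-carbon pieces together and let both ring alkenes close around it: first the seven-membered dioxasilepine ring, then the six-membered carbocycle as a [3.2.2] bicycle.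
3. Forward order: benzoate-bearing enal, asymmetric vinylation (C6), mixed diisopropylsilaketal with penta-1,4-dien-3-ol, double ring-closing metathesis (C4=C5, then C1=C2), osmylation of C1=C2, O2 acetate, tether removal, O3 benzoate, O6 methyl ether.
4. Stereochemistry: C6 comes from the catalytic enantioselective vinylation. C3 comes from the bridge, since only the cis-bridged bicycle can form and both diastereotopic vinyl groups converge on it. C1 and C2 come from osmylation on the face away from the bridge.

Key step: step 5

Remark on numbering: target numbering is used throughout: C1 = C(OH)(CH2OBz), C2 = CHOAc, C3 = CHOBz, C4=C5, C6 = CHOMe, C7 = exocyclic CH2.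
Assumption: the (−)-MIB/zinc catalyst adds the vinyl group to the Si face of enal 3, as it does with simple aldehydes, which corresponds to the S carbinol.

Step 1
Reactants: 1 2-methylidenepropane-1,3-diol
Product: 2 2-(hydroxymethyl)prop-2-en-1-yl benzoate
Conditions: BzCl (1 equiv), 1 (3 equiv), Et3N, DMAP (cat.), CH2Cl2, −20 to 0 °C
Reagents that add atoms: benzoyl chloride O=C(Cl)c1ccccc1
Why: Statistical mono-acylation (nucleophilic acyl substitution) of a symmetrical primary diol used in excess should give the monoester, with no stereocenter involved and surplus 1 removed by aqueous washing.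

Step 2
Reactants: 2 2-(hydroxymethyl)prop-2-en-1-yl benzoate
Product: 3 2-formylprop-2-en-1-yl benzoate
Conditions: MnO2 (activated, excess), CH2Cl2, rt; used without storage
Reagents that add atoms: none
Why: Allylic alcohol oxidation on the MnO2 surface should convert the primary allylic alcohol into the enal without touching the benzoate or moving the 1,1-disubstituted alkene.

Step 3
Reactants: 3 2-formylprop-2-en-1-yl benzoate
Product: 4 (3S)-3-hydroxy-2-methylidenepent-4-en-1-yl benzoate
Conditions: Zn(CH=CH2)2 (salt-free solution, 1.5 equiv), (2S)-(−)-3-exo-(morpholino)isoborneol [(−)-MIB, 5 mol %], PhMe, −10 °C; then sat. aq. NH4Cl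
Reagents that add atoms: divinylzinc C=C[Zn]C=C
Why: Amino-alcohol-catalysed enantioselective 1,2-addition of an alkenylzinc to an α-branched enal is expected to deliver the vinyl group to the Si face of the aldehyde, which sets the S carbinol that becomes C6 of the target.

Step 4
Reactants: 5 penta-1,4-dien-3-ol; 4 (3S)-3-hydroxy-2-methylidenepent-4-en-1-yl benzoate
Product: 7 (3S)-3-{[diisopropyl(penta-1,4-dien-3-yloxy)silyl]oxy}-2-methylidenepent-4-en-1-yl benzoate, via chlorosilane 6 (not isolated)
Conditions: (i) 5, iPr2SiCl2, Et3N, DMAP (cat.), CH2Cl2, 0 °C to rt; (ii) 4, imidazole, CH2Cl2, rt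
Reagents that add atoms: dichlorodiisopropylsilane CC(C)[Si](Cl)(Cl)C(C)C
Why: Two successive nucleophilic substitutions at silicon (silyl ether formation) should give the mixed silaketal, because the second displacement on the hindered alkoxychlorosilane 6 is much slower than the first and the carbinol stereocenter of 4 is not touched.

Step 5
Reactants: 7 (3S)-3-{[diisopropyl(penta-1,4-dien-3-yloxy)silyl]oxy}-2-methylidenepent-4-en-1-yl benzoate
Product: 9 [(3R,6S)-3,6-(diisopropylsilanediyldioxy)cyclohexa-1,4-dien-1-yl]methyl benzoate (a 3,3-diisopropyl-2,4-dioxa-3-silabicyclo[3.2.2]nona-6,8-diene), via cis-dioxasilepine 8 (not isolated)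
Conditions: RuCl2(=CH-C6H4-2-OiPr)(H2IMes) (second-generation Hoveyda–Grubbs catalyst, 10 mol %), 2,6-dichloro-1,4-benzoquinone (20 mol %), PhMe (0.003 M), 80 °C
Reagents that add atoms: none
Why: A ruthenium alkylidene generated at a monosubstituted vinyl group runs two consecutive ring-closing olefin metatheses ([2+2] to a ruthenacyclobutane, then retro-[2+2], each with loss of ethylene): the first makes C4=C5, the second makes C1=C2, whose σ component is the C1–C2 bond of the target. The closest known reaction type is the temporary-silicon-tethered ring-closing metathesis of mixed bis(allyloxy)silanes, including those of penta-1,4-dien-3-ol, here carried on by a second closure in the same flask. The first closure forms the seven-membered 1,3-dioxa-2-silacyclohept-5-ene ring of 8 (ring-enforced Z alkene), and the second joins the vinyl group left on C3 to the 1,1-disubstituted alkene on C6 across that ring, which closes the six-membered carbocycle as a cyclohexa-1,4-diene and gives the 2,4-dioxa-3-silabicyclo[3.2.2]nona-6,8-diene. The one new stereocenter, C3 (the former divinylcarbinol carbon), is controlled by the O3–Si–O6 bridge: the bicycle can exist only with both oxygens on one ring face, so whichever diastereotopic vinyl group reacts first, the cis monocycle goes on to 9 while a trans monocycle cannot and is reopened by the ethylene-derived Ru=CH2 species, which makes the step stereoconvergent. The step needs ring closure to beat cross-metathesis and the doubly allylic, oxygen-bearing C–H bonds to stay in place; high dilution should secure the first, and the benzoquinone additive, which intercepts ruthenium hydrides, the second. C6, set in step 3, is a spectator because no bond to it is made or broken.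

Step 6
Reactants: 9 [(3R,6S)-3,6-(diisopropylsilanediyldioxy)cyclohexa-1,4-dien-1-yl]methyl benzoate
Product: 10 [(1S,2S,3R,6S)-1,2-dihydroxy-3,6-(diisopropylsilanediyldioxy)cyclohex-4-en-1-yl]methyl benzoate
Conditions: OsO4 (2 mol %), (DHQ)2PHAL (5 mol %), NMO (1.1 equiv), acetone/H2O, 0 °C
Reagents that add atoms: osmium tetroxide O=[Os](=O)(=O)=O; N-methylmorpholine N-oxide C[N+]1([O-])CCOCC1; water O
Why: Ligand-accelerated osmium-catalysed syn-dihydroxylation should pick the trisubstituted C1=C2 alkene, whose benzoyloxymethyl arm suits the aryl-binding pocket of the ligand, over the cis-disubstituted C4=C5 alkene, and should add both oxygens on the face away from the O–Si–O bridge (substrate bias and ligand preference coincide), which sets C1 and C2 with their hydroxyls trans to O6 and O3.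

Step 7
Reactants: 10 [(1S,2S,3R,6S)-1,2-dihydroxy-3,6-(diisopropylsilanediyldioxy)cyclohex-4-en-1-yl]methyl benzoate
Product: 11 [(1S,2S,3R,6S)-2-acetoxy-1-hydroxy-3,6-(diisopropylsilanediyldioxy)cyclohex-4-en-1-yl]methyl benzoate
Conditions: Ac2O (1.5 equiv), pyridine, DMAP (5 mol %), CH2Cl2, 0 °C
Reagents that add atoms: acetic anhydride CC(=O)OC(C)=O
Why: DMAP-catalysed acylation (nucleophilic acyl substitution) should esterify the secondary C2 hydroxyl while the tertiary C1 hydroxyl is too hindered to react at 0 °C, with no stereocenter affected.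

Step 8
Reactants: 11 [(1S,2S,3R,6S)-2-acetoxy-1-hydroxy-3,6-(diisopropylsilanediyldioxy)cyclohex-4-en-1-yl]methyl benzoate
Product: 12 [(1R,2S,3R,6S)-2-acetoxy-1,3,6-trihydroxycyclohex-4-en-1-yl]methyl benzoate
Conditions: HF·pyridine, pyridine, THF, 0 °C to rt
Reagents that add atoms: none
Why: Fluoride-driven cleavage of both Si–O bonds (silyl ether deprotection) should remove the tether under buffered, mildly acidic conditions that do not favour acyl migration, with all configurations retained because only O–Si bonds break.

Step 9
Reactants: 12 [(1R,2S,3R,6S)-2-acetoxy-1,3,6-trihydroxycyclohex-4-en-1-yl]methyl benzoate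
Product: 13 [(1R,2S,3R,6S)-2-acetoxy-3-(benzoyloxy)-1,6-dihydroxycyclohex-4-en-1-yl]methyl benzoate
Conditions: BzCl (1.05 equiv), pyridine, CH2Cl2, −40 °C
Reagents that add atoms: benzoyl chloride O=C(Cl)c1ccccc1
Why: Kinetically controlled acylation (nucleophilic acyl substitution) should take the less hindered allylic C3 hydroxyl, which is flanked by a CH carbon, in preference to the C6 hydroxyl next to the fully substituted C1 and to the tertiary C1 hydroxyl, with no C–O bond broken.

Step 10
Reactants: 13 [(1R,2S,3R,6S)-2-acetoxy-3-(benzoyloxy)-1,6-dihydroxycyclohex-4-en-1-yl]methyl benzoate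
Product: 14 [(1R,2S,3R,6S)-2-acetoxy-3-(benzoyloxy)-1-hydroxy-6-methoxycyclohex-4-en-1-yl]methyl benzoate (target)
Conditions: Me3OBF4 (3 equiv), 1,8-bis(dimethylamino)naphthalene (3 equiv), 4 Å MS, CH2Cl2, 0 °C to rt
Reagents that add atoms: trimethyloxonium tetrafluoroborate C[O+](C)C.F[B-](F)(F)F
Why: O-alkylation with a trialkyloxonium salt (SN2 at methyl) in the presence of a non-nucleophilic proton scavenger should methylate the only secondary hydroxyl under conditions too mild for ester migration or for alkylation of the tertiary C1 hydroxyl, leaving all four stereocenters unchanged.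

**Compound list**
1 | 2-methylidenepropane-1,3-diol | C=C(CO)CO | starting material
2 | 2-(hydroxymethyl)prop-2-en-1-yl benzoate | C=C(CO)COC(=O)c1ccccc1 | intermediate
3 | 2-formylprop-2-en-1-yl benzoate | C=C(C=O)COC(=O)c1ccccc1 | intermediate
4 | (3S)-3-hydroxy-2-methylidenepent-4-en-1-yl benzoate | C=C[C@H](O)C(=C)COC(=O)c1ccccc1 | intermediate
5 | penta-1,4-dien-3-ol | C=CC(O)C=C | starting material
6 | chloro(diisopropyl)(penta-1,4-dien-3-yloxy)silane | C=CC(C=C)O[Si](Cl)(C(C)C)C(C)C | intermediate (not isolated)
7 | (3S)-3-{[diisopropyl(penta-1,4-dien-3-yloxy)silyl]oxy}-2-methylidenepent-4-en-1-yl benzoate | C=C[C@H](O[Si](C(C)C)(C(C)C)OC(C=C)C=C)C(=C)COC(=O)c1ccccc1 | intermediate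
8 | 2-[(4S,7S)-2,2-diisopropyl-7-vinyl-4,7-dihydro-1,3,2-dioxasilepin-4-yl]prop-2-en-1-yl benzoate (cis) | CC(C)[Si]1(C(C)C)O[C@@H](C=C)/C=C\[C@H](O1)C(=C)COC(=O)c2ccccc2 | intermediate (not isolated)
9 | [(3R,6S)-3,6-(diisopropylsilanediyldioxy)cyclohexa-1,4-dien-1-yl]methyl benzoate | CC(C)[Si]1(C(C)C)O[C@H]2C=C[C@@H](O1)C=C2COC(=O)c3ccccc3 | intermediate
10 | [(1S,2S,3R,6S)-1,2-dihydroxy-3,6-(diisopropylsilanediyldioxy)cyclohex-4-en-1-yl]methyl benzoate | CC(C)[Si]1(C(C)C)O[C@H]2C=C[C@@H](O1)[C@H](O)[C@@]2(O)COC(=O)c3ccccc3 | intermediate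
11 | [(1S,2S,3R,6S)-2-acetoxy-1-hydroxy-3,6-(diisopropylsilanediyldioxy)cyclohex-4-en-1-yl]methyl benzoate | CC(C)[Si]1(C(C)C)O[C@H]2C=C[C@@H](O1)[C@H](OC(C)=O)[C@@]2(O)COC(=O)c3ccccc3 | intermediate
12 | [(1R,2S,3R,6S)-2-acetoxy-1,3,6-trihydroxycyclohex-4-en-1-yl]methyl benzoate | O[C@H]1C=C[C@@H](O)[C@H](OC(C)=O)[C@@]1(O)COC(=O)c1ccccc1 | intermediate
13 | [(1R,2S,3R,6S)-2-acetoxy-3-(benzoyloxy)-1,6-dihydroxycyclohex-4-en-1-yl]methyl benzoate | O[C@H]1C=C[C@@H](OC(=O)c2ccccc2)[C@H](OC(C)=O)[C@@]1(O)COC(=O)c1ccccc1 | intermediate
14 | [(1R,2S,3R,6S)-2-acetoxy-3-(benzoyloxy)-1-hydroxy-6-methoxycyclohex-4-en-1-yl]methyl benzoate | CO[C@H]1C=C[C@@H](OC(=O)c2ccccc2)[C@H](OC(C)=O)[C@@]1(O)COC(=O)c1ccccc1 | target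

**Totals and risks**
Total step count: 10. Longest linear sequence: 10 steps (1 to 14); 5 enters at step 4.

Most likely to fail, step 5: the second, transannular ring closure may stall at the monocyclic stage, or intermolecular metathesis and olefin migration may take over. Fallback (stepwise, unbridged closure): it sets out from 7. With RuCl2(=CHPh)(PCy3)2 (first-generation Grubbs catalyst, CH2Cl2, 40 °C), which does not engage the 1,1-disubstituted alkene, only the seven-membered ring should close, and the cis-dioxasilepine 8 would be isolated and separated from any trans isomer. HF·pyridine would then free the (Z)-triene diol F1, and TESCl/imidazole would give the bis(triethylsilyl) ether F2. An ordinary ring closure with RuCl2(=CHPh)(PCy3)(H2IMes) (second-generation Grubbs catalyst) should give the unbridged cyclohexa-1,4-diene F3. Osmylation as in step 6, on the face away from the two silyloxy groups, would give the diol F4, and acetylation as in step 7 the acetate F5. HF·pyridine would remove both silyl groups and the fallback comes back to the route at 12.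

Second, step 6: the osmylation may discriminate poorly between the two ring alkenes, or may run on to a tetraol. Fallback (hydroxyl-directed osmylation): it sets out from 9. DIBAL-H (CH2Cl2, −78 °C) would cleave the benzoate to the allylic alcohol F6. Stoichiometric OsO4·TMEDA (CH2Cl2, −78 °C), hydrogen-bonded to the C7 hydroxyl, should be delivered only to the alkene that carries this hydroxymethyl group, again on the face away from the silicon bridge, and cleavage of the osmate ester (aq. Na2SO3) would give the triol F7. BzCl/2,4,6-collidine at −78 °C would benzoylate the primary hydroxyl again and the fallback comes back to the route at 10.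

Third, step 9: the acylation may not distinguish the two secondary allylic hydroxyls well enough, or the acetyl group may migrate under base. Fallback (reversed order, tin-directed etherification): it sets out from 12. Bu2SnO (PhMe, reflux) should form the stannylene acetal on the only free vicinal diol (O1/O6), and CsF/MeI (DMF) would alkylate its secondary oxygen to give the methyl ether F8. The single remaining secondary hydroxyl (C3) would then be benzoylated with BzCl/pyridine/DMAP, and the fallback comes back to the route at 14.

**Further compounds**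
F1 | step 5 | (3S,4Z,6S)-3,6-dihydroxy-2-methylideneocta-4,7-dien-1-yl benzoate | C=C[C@H](O)/C=C\[C@H](O)C(=C)COC(=O)c1ccccc1
F2 | step 5 | (3S,4Z,6S)-2-methylidene-3,6-bis(triethylsilyloxy)octa-4,7-dien-1-yl benzoate | C=C[C@H](O[Si](CC)(CC)CC)/C=C\[C@H](O[Si](CC)(CC)CC)C(=C)COC(=O)c1ccccc1
F3 | step 5 | [(3R,6S)-3,6-bis(triethylsilyloxy)cyclohexa-1,4-dien-1-yl]methyl benzoate | CC[Si](CC)(CC)O[C@H]1C=C[C@@H](O[Si](CC)(CC)CC)C=C1COC(=O)c1ccccc1
F4 | step 5 | [(1S,2S,3R,6S)-1,2-dihydroxy-3,6-bis(triethylsilyloxy)cyclohex-4-en-1-yl]methyl benzoate | CC[Si](CC)(CC)O[C@H]1C=C[C@@H](O[Si](CC)(CC)CC)[C@H](O)[C@@]1(O)COC(=O)c1ccccc1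
F5 | step 5 | [(1S,2S,3R,6S)-2-acetoxy-1-hydroxy-3,6-bis(triethylsilyloxy)cyclohex-4-en-1-yl]methyl benzoate | CC[Si](CC)(CC)O[C@H]1C=C[C@@H](O[Si](CC)(CC)CC)[C@H](OC(C)=O)[C@@]1(O)COC(=O)c1ccccc1
F6 | step 6 | [(3R,6S)-3,6-(diisopropylsilanediyldioxy)cyclohexa-1,4-dien-1-yl]methanol | CC(C)[Si]1(C(C)C)O[C@H]2C=C[C@@H](O1)C=C2CO
F7 | step 6 | (1S,2S,3R,6S)-1-(hydroxymethyl)-3,6-(diisopropylsilanediyldioxy)cyclohex-4-ene-1,2-diol | CC(C)[Si]1(C(C)C)O[C@H]2C=C[C@@H](O1)[C@H](O)[C@@]2(O)CO
F8 | step 9 | [(1R,2S,3R,6S)-2-acetoxy-1,3-dihydroxy-6-methoxycyclohex-4-en-1-yl]methyl benzoate | CO[C@H]1C=C[C@@H](O)[C@H](OC(C)=O)[C@@]1(O)COC(=O)c1ccccc1
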